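**Retrosynthetic overview**

- The strategy rests on the substitution pattern of the quinone ring (C1 carbonyl, C2 methoxy, C3 hydrogen, C4 carbonyl, C5 methyl, C6 docosyl). The oxygens on C2 and C4 are meta to each other and the long chain on C6 sits beside the one-carbon branch on C5. This is the pattern of a 6-alkylresorcylate, a tetraketide primed by a fatty acyl unit, in which ring bond C5–C6 is the aldol bond.
- The C1 oxygen is installed last by para-oxidation of the phenol at C4. The C5 methyl is traced back to the ester carbon of a resorcylate, and the C2 methoxy to the resorcylate hydroxyl that is not hydrogen-bonded to the ester.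
- The resorcylate is disconnected at C5–C6 by intramolecular aldol/aromatisation to linear methyl 3,5,7-trioxononacosanoate. This is the only ring formed, closed at step 3 and oxidised to the quinone ring at the end.
- The triketo ester comes from terminal C-acylation of the trianion of methyl 3,5-dioxohexanoate (from dehydroacetic acid) with methyl tricosanoate.

Key step: step 3

Remark: 1,3-dicarbonyl compounds are drawn as keto tautomers although they are largely enolised. The target and all isolated intermediates are achiral; aldol 7 is an unassigned diastereomer mixture that is never isolated. Mg(OMe)2 and LiN(i-Pr)2 are taken as purchased solutions.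

**Step 1**
Reactants: 1 dehydroacetic acid (3-acetyl-4-hydroxy-6-methyl-2H-pyran-2-one)
Product: 3 methyl 3,5-dioxohexanoate, via methyl 2-acetyl-3,5-dioxohexanoate 2 (not isolated)
Conditions: Mg(OMe)2 (ca. 1.5 equiv), MeOH, reflux; then aq. HCl, 0 °C; distillation
Reagents that add atoms: magnesium dimethoxide Mg(OMe)2, C[O-].C[O-].[Mg+2]; methanol, CO
Why: Methoxide opens the enol lactone by acyl substitution to the triacylmethane 2, which loses its acetyl group as methyl acetate by retro-Claisen cleavage, while the magnesium chelate of the resulting β,δ-diketo ester resists further cleavage (known methanolysis–deacetylation of dehydroacetic acid).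

**Step 2**
Reactants: 3 methyl 3,5-dioxohexanoate (2.0 equiv); 4 methyl tricosanoate
Product: 6 methyl 3,5,7-trioxononacosanoate, via trilithium trienolate of methyl 3,5-dioxohexanoate 5 (not isolated)
Conditions: LiN(i-Pr)2 (3.05 equiv per 3), THF, −78 → 0 °C; then 4 in THF, 0 °C → rt; cold dilute aq. HCl quench; crude 6 used directly
Reagents that add atoms: none
Why: Claisen-type C-acylation of a polyanion: the terminal carbanion of trienolate 5, the last formed and most nucleophilic site, attacks the ester carbonyl of 4 with loss of methoxide, and the second equivalent of 5 takes up the acidic proton of the new 1,3-diketone unit so that acylation is not stopped by proton transfer.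

**Step 3**
Reactants: 6 methyl 3,5,7-trioxononacosanoate
Product: 8 methyl 2-docosyl-4,6-dihydroxybenzoate, via methyl 2-docosyl-2-hydroxy-4,6-dioxocyclohexane-1-carboxylate 7 (not isolated)
Conditions: K2CO3 (1.5 equiv), MeOH–THF–H2O, rt; then aq. HCl to pH 2, rt
Reagents that add atoms: none
Why: Base-mediated intramolecular aldol condensation followed by aromatisation: carbonate generates the enolate of the C2 methylene of 6 (flanked by the ester and the C3 ketone), which adds to the C7 ketone to give cyclic aldol 7, and E1cB loss of water plus enolisation of the two ring ketones (completed on acidification) should deliver the benzene ring of 8. The closest known reaction type is the biomimetic cyclisation of 3,5,7-triketo acids and esters to β-resorcylates, the laboratory counterpart of the fold used by alkylresorcylate-forming polyketide synthases. The single ring closes in the 6-(enolexo)-exo-trig mode, and the new bond between chain C2 and chain C7 is ring bond C5–C6 of the target. No stereocentre survives, since the two created in 7 are destroyed by dehydration and aromatisation. The step needs selectivity for this C-aldol over Claisen closure of the C6 enolate onto the ester (which would lead to an acylphloroglucinol), over O-cyclisation to pyrones and over retro-Claisen chain cleavage; the C7 ketone is the more electrophilic acceptor, a weak non-chelating base at room temperature offers no magnesium- or alkoxide-driven attack on the ester, strong acid is withheld until the C–C bond exists, and irreversible aromatisation drains the aldol equilibrium.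

**Step 4**
Reactants: 8 methyl 2-docosyl-4,6-dihydroxybenzoate
Product: 9 methyl 2-docosyl-6-hydroxy-4-methoxybenzoate
Conditions: MeI (1.1 equiv), K2CO3 (1.2 equiv), acetone, rt → 40 °C
Reagents that add atoms: iodomethane, CI
Why: Williamson etherification that discriminates the two phenols: the hydroxyl ortho to the ester is held in an intramolecular hydrogen bond to the carbonyl and is far less nucleophilic than the free hydroxyl para to the ester, so one equivalent of MeI should alkylate only the latter.

**Step 5**
Reactants: 9 methyl 2-docosyl-6-hydroxy-4-methoxybenzoate
Product: 10 3-docosyl-2-(hydroxymethyl)-5-methoxyphenol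
Conditions: LiAlH4 (3 equiv), THF, 0 °C → reflux; then H2O, aq. NH4Cl, 0 °C; crude 10 used at once
Reagents that add atoms: none
Why: Hydride reduction of an ester by LiAlH4: after the phenol is deprotonated (hydrogen evolution, hence excess reagent and heating) the chelated ester is reduced to the primary benzylic alcohol, while the aryl methyl ether and the alkyl chain are inert; any over-reduction to 11 only anticipates step 6.

**Step 6**
Reactants: 10 3-docosyl-2-(hydroxymethyl)-5-methoxyphenol
Product: 11 3-docosyl-5-methoxy-2-methylphenol
Conditions: Et3SiH (3 equiv), CF3CO2H (10 equiv), CH2Cl2, −20 → 0 °C, slow addition of 10 to the reagent mixture; aq. NaHCO3 work-up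
Reagents that add atoms: none
Why: Ionic hydrogenation: CF3CO2H ionises the benzylic alcohol to a cation stabilised by the ortho hydroxyl and the para methoxy group, which takes hydride from Et3SiH to leave the ring methyl group, inverse addition keeping the cation concentration low.

**Step 7**
Reactants: 11 3-docosyl-5-methoxy-2-methylphenol
Product: 12 3-docosyl-5-methoxy-2-methylcyclohexa-2,5-diene-1,4-dione (the target, CNP0219396.0)
Conditions: (KSO3)2NO (2.5 equiv), KH2PO4 (aq.), MeN(n-C8H17)3Cl (cat.), CH2Cl2–H2O, rt
Reagents that add atoms: potassium nitrosodisulfonate (KSO3)2NO, [K+].[K+].[O]N(S(=O)(=O)[O-])S(=O)(=O)[O-]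
Why: Teuber oxidation: the nitroxyl radical removes the phenolic hydrogen and a second equivalent delivers oxygen to the unsubstituted carbon para to the hydroxyl (between the docosyl and methoxy carbons), giving the 1,4-quinone after loss of imidodisulfonate, with the ammonium salt carrying the oxidant to the lipophilic phenol.

**Compound list**

1 | dehydroacetic acid (3-acetyl-4-hydroxy-6-methyl-2H-pyran-2-one) | CC(=O)C1=C(O)C=C(C)OC1=O | starting material
2 | methyl 2-acetyl-3,5-dioxohexanoate | COC(=O)C(C(C)=O)C(=O)CC(C)=O | intermediate (not isolated)
3 | methyl 3,5-dioxohexanoate | COC(=O)CC(=O)CC(C)=O | intermediate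
4 | methyl tricosanoate | CCCCCCCCCCCCCCCCCCCCCCC(=O)OC | starting material
5 | trilithium trienolate of methyl 3,5-dioxohexanoate | [Li+].[Li+].[Li+].C=C([O-])C=C([O-])C=C([O-])OC | intermediate (not isolated)
6 | methyl 3,5,7-trioxononacosanoate | CCCCCCCCCCCCCCCCCCCCCCC(=O)CC(=O)CC(=O)CC(=O)OC | intermediate
7 | methyl 2-docosyl-2-hydroxy-4,6-dioxocyclohexane-1-carboxylate (diastereomer mixture) | CCCCCCCCCCCCCCCCCCCCCCC1(O)CC(=O)CC(=O)C1C(=O)OC | intermediate (not isolated)
8 | methyl 2-docosyl-4,6-dihydroxybenzoate | COC(=O)c1c(O)cc(O)cc1CCCCCCCCCCCCCCCCCCCCCC | intermediate
9 | methyl 2-docosyl-6-hydroxy-4-methoxybenzoate | COC(=O)c1c(O)cc(OC)cc1CCCCCCCCCCCCCCCCCCCCCC | intermediate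
10 | 3-docosyl-2-(hydroxymethyl)-5-methoxyphenol | OCc1c(O)cc(OC)cc1CCCCCCCCCCCCCCCCCCCCCC | intermediate
11 | 3-docosyl-5-methoxy-2-methylphenol | Cc1c(O)cc(OC)cc1CCCCCCCCCCCCCCCCCCCCCC | intermediate
12 | 3-docosyl-5-methoxy-2-methylcyclohexa-2,5-diene-1,4-dione | CCCCCCCCCCCCCCCCCCCCCCC1=C(C)C(=O)C=C(OC)C1=O | target

**Step count and risks**

Total step count: 7. Longest linear sequence: 7 steps (1 → 12); methyl tricosanoate 4 enters at step 2.

Steps most likely to fail:

1. Step 3 (key step). The ring may close through the wrong nucleophile: the C6 enolate onto the ester (Claisen), an enol oxygen onto a carbonyl (pyrone formation), or the chain may be cut by retro-Claisen cleavage before the C2-to-C7 aldol occurs. The fallback performs the same aldol on the free triketo acid, whose carboxylate cannot act as a Claisen acceptor. It sets out from 4: the dianion of pentane-2,4-dione (NaH, then n-BuLi, THF, 0 °C, two equivalents per ester) is acylated by 4 to octacosane-2,4,6-trione F1. F1 is carboxylated at its methyl terminus (LiN(i-Pr)2, 3 equiv, THF, 0 °C; then CO2) to 3,5,7-trioxononacosanoic acid F2. F2 is cyclised in aqueous KHCO3–THF at room temperature and acidified cold to 2-docosyl-4,6-dihydroxybenzoic acid F3. MeI (2.2 equiv) with K2CO3 in acetone then esterifies the carboxylate and etherifies the non-chelated hydroxyl in one operation, so the route is rejoined at 9.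

2. Step 2. Proton transfer from the α-methylene of the long-chain ester, or from the newly formed diketone, to the trienolate may outrun C-acylation; the limited solubility of the C23 ester in cold THF adds to this and favours recovery of 4 or its self-condensation. The fallback changes the acyl donor to one that releases the diketone only on quench. It sets out from 4, which with MeNHOMe·HCl and i-PrMgCl in THF at −20 → 0 °C should give N-methoxy-N-methyltricosanamide F4. F4 is added to trienolate 5 (1.3 equiv, THF, −78 → 0 °C); the amide adduct does not collapse until the acidic quench, so one equivalent of polyanion suffices and the route is rejoined at 6.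

3. Step 6. The electron-rich benzylic cation may be captured by a second arene molecule (Friedel–Crafts oligomerisation to diarylmethanes) faster than it takes hydride from the silane. The fallback moves the deoxygenation to the basic side and sets out from 9. Heating 9 with excess NaAlH2(OCH2CH2OMe)2 in toluene or xylene at reflux should reduce the salicylate through its aluminium phenoxide to an ortho-quinone methide that is reduced by hydride at once, in a medium free of acid. This replaces steps 5 and 6 and rejoins the route at 11 without 10 being isolated. This fallback adds no compound to the list (none F0).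

**Further compounds**

F1 | step 3 | octacosane-2,4,6-trione | CCCCCCCCCCCCCCCCCCCCCCC(=O)CC(=O)CC(C)=O
F2 | step 3 | 3,5,7-trioxononacosanoic acid | CCCCCCCCCCCCCCCCCCCCCCC(=O)CC(=O)CC(=O)CC(=O)O
F3 | step 3 | 2-docosyl-4,6-dihydroxybenzoic acid | OC(=O)c1c(O)cc(O)cc1CCCCCCCCCCCCCCCCCCCCCC
F4 | step 2 | N-methoxy-N-methyltricosanamide | CCCCCCCCCCCCCCCCCCCCCCC(=O)N(C)OC
F0 | step 6 | none | none
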